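Ring B is disconnected as a cyclohexene. The trans C2–Cl/C3–Br pair is a masked C2=C3 alkene, which places methyl-bearing C3 para to spiro carbon C6, and the exocyclic C7=C14 methylene next to C6 is a masked ketone. Ring B is therefore a Diels–Alder retron: isoprene supplies C1–C4, the exocyclic enone C5=C6–C7=O of an enantioenriched bromo-ketone (ring A, from a stereospecific bromonium cyclisation) supplies C5 and C6. One cycloaddition closes ring B through the C1–C6 and C4–C5 bonds and sets the quaternary spiro centre, steered by the C11 gem-dimethyl group and the C10 bromide. Epoxide opening, bromide substitution and methylenation complete the target.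

Key step: step 7

Remark: chamigrane numbering is used throughout (ring B = C1–C5, spiro carbon C6, ring A = C7–C11, exocyclic CH2 = C14); the target is (2R,3R,6S,10S).
Remark: in step 1 the ligand enantiomer is assumed to be the one that delivers the (S)-bromochloride.

Step 1
Reactants: 1 prenol (3-methylbut-2-en-1-ol)
Product: 2 (2S)-2-bromo-3-chloro-3-methylbutan-1-ol
Conditions: NBS, ClTi(OiPr)3 (1.1 equiv), Schiff-base ligand 2-[(3,5-di-tert-butyl-2-hydroxybenzylidene)amino]-3,3-dimethyl-1,1-diphenylbutan-1-ol (20 mol %), hexanes, −20 °C
Reagents that add atoms: N-bromosuccinimide, O=C1CCC(=O)N1Br; chlorotitanium triisopropoxide, CC(C)O[Ti](Cl)(OC(C)C)OC(C)C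
Why: Titanium-mediated, ligand-controlled enantioselective bromochlorination of an allylic alcohol, in which the ligated titanium alkoxide delivers chloride to the tertiary carbon of the NBS-derived bromonium ion anti to bromine, so the ligand enantiomer sets the single stereocentre (C2, S).

Step 2
Reactants: 2 (2S)-2-bromo-3-chloro-3-methylbutan-1-ol
Product: 3 (2S)-2-bromo-3-chloro-3-methylbutyl trifluoromethanesulfonate
Conditions: Tf2O, 2,6-lutidine, CH2Cl2, −78 °C
Reagents that add atoms: trifluoromethanesulfonic anhydride, O=S(=O)(OS(=O)(=O)C(F)(F)F)C(F)(F)F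
Why: O-Sulfonylation of the primary alcohol gives a leaving group reactive enough for SN2 at a β-branched carbon, and the stereocentre is not touched.

Step 3
Reactants: 3 (2S)-2-bromo-3-chloro-3-methylbutyl trifluoromethanesulfonate; 4 methyl acetoacetate
Product: 6 methyl (6S)-6-bromo-7-chloro-7-methyl-3-oxooctanoate, via sodium lithium dianion 5 (not isolated)
Conditions: 4, NaH, THF, 0 °C; n-BuLi, 0 °C; then 3, −78 → −30 °C; then 1 M HCl
Reagents that add atoms: none
Why: Weiler dianion γ-alkylation, in which the terminal carbanion of 5 displaces the primary triflate by SN2 at low temperature, where E2 loss of triflate should be slower, and the C–Br stereocentre is carried through unchanged.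

Step 4
Reactants: 6 methyl (6S)-6-bromo-7-chloro-7-methyl-3-oxooctanoate
Product: 7 methyl (2E,6S)-6-bromo-7-chloro-3-methoxy-7-methyloct-2-enoate
Conditions: HC(OMe)3, H2SO4 (cat.), MeOH, 23 °C
Reagents that add atoms: trimethyl orthoformate, COC(OC)OC
Why: Acid-catalysed enol-ether formation via the dimethyl ketal gives the conjugated (E)-β-methoxy enoate as the thermodynamic product and removes the free ketone oxygen that could otherwise cyclise through oxygen in step 5.

Step 5
Reactants: 7 methyl (2E,6S)-6-bromo-7-chloro-3-methoxy-7-methyloct-2-enoate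
Product: 9 methyl (5S)-5-bromo-2-methoxy-6,6-dimethylcyclohex-1-ene-1-carboxylate, via bromiranium ion 8 (not isolated)
Conditions: (CF3)2CHOH, 23 °C
Reagents that add atoms: none
Why: Stereospecific bromonium-initiated cation–olefin cyclisation, in which solvolysis of the tertiary chloride with anchimeric assistance by bromine gives ion 8 without loss of configuration, the nucleophilic α-carbon of the β-methoxy enoate attacks its tertiary carbon in a six-membered (6-endo) closure, and proton loss restores the enol ether, so the C–Br centre (S) is retained.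

Step 6
Reactants: 9 methyl (5S)-5-bromo-2-methoxy-6,6-dimethylcyclohex-1-ene-1-carboxylate
Product: 11 (4S)-4-bromo-3,3-dimethyl-2-methylidenecyclohexan-1-one, via allylic alcohol 10 (not isolated)
Conditions: i-Bu2AlH, CH2Cl2, −78 °C; then 1 M H2SO4, THF, 0 °C
Reagents that add atoms: water, O
Why: Ester reduction followed by acid-mediated allylic transposition and hydrolysis of the β-alkoxy allylic alcohol (Stork–Danheiser-type sequence) unveils the α-methylene ketone without forming a stereocentre, and the enone is used at once to avoid dimerisation.

Step 7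
Reactants: 11 (4S)-4-bromo-3,3-dimethyl-2-methylidenecyclohexan-1-one; 12 isoprene
Product: 13 (6R,10S)-10-bromo-3,11,11-trimethylspiro[5.5]undec-2-en-7-one
Conditions: EtAlCl2 (20 mol %), isoprene (5 equiv), CH2Cl2, −78 → −20 °C
Reagents that add atoms: none
Why: EtAlCl2 coordinates the ketone of the s-cis-locked exocyclic enone C5=C6–C7=O and lowers its LUMO, and isoprene adds in a normal-electron-demand, asynchronous [4+2] cycloaddition (Diels–Alder reaction) in which the C4–C5 bond is advanced and ring B is completed as C1–C6 forms at the quaternary carbon. The closest known reaction type is the Lewis-acid-promoted Diels–Alder spiroannulation of 2-methylidenecycloalkanones with 2-substituted butadienes. Ring B (six-membered) is closed by intermolecular [4+2] cycloaddition. The only new stereocentre, C6, is controlled by ring A: with C10–Br equatorial, the axial C11 methyl group shields one face of the exocyclic alkene, the diene adds to the opposite face, and C1 ends trans to bromine (6R,10S in 13, the relative configuration of the target). The step needs "para" regioselectivity, secured by the larger HOMO coefficient at the isoprene CH2 next to the methyl-bearing carbon pairing with the β-carbon C5 and sharpened by the Lewis acid, and it needs cycloaddition to outrun hetero-Diels–Alder dimerisation of the enone, secured by excess isoprene at low temperature.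

Step 8
Reactants: 13 (6R,10S)-10-bromo-3,11,11-trimethylspiro[5.5]undec-2-en-7-one
Product: 14 (2S,3R,6R,10S)-10-bromo-2,3-epoxy-3,11,11-trimethylspiro[5.5]undecan-7-one
Conditions: mCPBA, CH2Cl2, 0 °C
Reagents that add atoms: 3-chloroperbenzoic acid, OOC(=O)c1cccc(Cl)c1
Why: Prilezhaev epoxidation of the trisubstituted alkene, faster than Baeyer–Villiger oxidation of the hindered ketone, in which the peracid approaches the face of C2=C3 anti to the pseudo-axial C7 carbonyl carbon on C6 and so sets C2 (S) and C3 (R).

Step 9
Reactants: 14 (2S,3R,6R,10S)-10-bromo-2,3-epoxy-3,11,11-trimethylspiro[5.5]undecan-7-one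
Product: 15 (2R,3R,6R,10S)-10-bromo-2-chloro-3-hydroxy-3,11,11-trimethylspiro[5.5]undecan-7-one
Conditions: LiCl, AcOH, THF, 23 °C
Reagents that add atoms: lithium chloride, [Li+].[Cl-]
Why: Trans-diaxial (Fürst–Plattner) SN2 opening of the trisubstituted epoxide by chloride at the secondary carbon C2 with inversion (C2 becomes R, chlorine syn to C7), in the same sense as the opening of 2α,3α-epoxy steroids at C2, leaves the tertiary C3–OH antiperiplanar to chlorine.

Step 10
Reactants: 15 (2R,3R,6R,10S)-10-bromo-2-chloro-3-hydroxy-3,11,11-trimethylspiro[5.5]undecan-7-one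
Product: 16 (2R,3R,6R,10S)-3,10-dibromo-2-chloro-3,11,11-trimethylspiro[5.5]undecan-7-one
Conditions: Me3SiBr, CH2Cl2, −20 → 0 °C
Reagents that add atoms: bromotrimethylsilane, C[Si](C)(C)Br
Why: SN1-type substitution of the tertiary alcohol after O-silylation, in which the antiperiplanar axial chlorine assists ionisation and bromide enters C3 axially from the open face anti to chlorine and to C7, giving net retention (C3 R) and the trans-diaxial product with equatorial methyl, which is also the more stable C3 epimer.

Step 11
Reactants: 16 (2R,3R,6R,10S)-3,10-dibromo-2-chloro-3,11,11-trimethylspiro[5.5]undecan-7-one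
Product: 17 (2R,3R,6S,10S)-3,10-dibromo-2-chloro-3,11,11-trimethyl-7-methylidenespiro[5.5]undecane
Conditions: Cp2TiMe2, toluene, 70 °C, dark
Reagents that add atoms: dimethyltitanocene, C[Ti](C)(C1C=CC=C1)C1C=CC=C1
Why: Petasis methylenation through thermally generated Cp2Ti=CH2 ([2+2] then retro-[2+2]) is non-basic and suited to the hindered α-quaternary ketone while sparing the tertiary bromide, and no stereocentre is affected (C6 changes from R to S only through the change in CIP priorities).

Compound list
1 | prenol (3-methylbut-2-en-1-ol) | CC(C)=CCO | starting material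
2 | (2S)-2-bromo-3-chloro-3-methylbutan-1-ol | OC[C@H](Br)C(C)(C)Cl | intermediate
3 | (2S)-2-bromo-3-chloro-3-methylbutyl trifluoromethanesulfonate | O=S(=O)(OC[C@H](Br)C(C)(C)Cl)C(F)(F)F | intermediate
4 | methyl acetoacetate | COC(=O)CC(C)=O | starting material
5 | sodium lithium dianion of methyl acetoacetate | [Na+].[Li+].[CH2-]C(=O)[CH-]C(=O)OC | intermediate (not isolated)
6 | methyl (6S)-6-bromo-7-chloro-7-methyl-3-oxooctanoate | COC(=O)CC(=O)CC[C@H](Br)C(C)(C)Cl | intermediate
7 | methyl (2E,6S)-6-bromo-7-chloro-3-methoxy-7-methyloct-2-enoate | COC(=O)/C=C(/OC)CC[C@H](Br)C(C)(C)Cl | intermediate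
8 | (6S)-bromiranium ion formed from 7 by loss of chloride (bromine bridging C6 and C7 of the chain) | COC(=O)/C=C(/OC)CC[C@@H]1[Br+]C1(C)C | intermediate (not isolated)
9 | methyl (5S)-5-bromo-2-methoxy-6,6-dimethylcyclohex-1-ene-1-carboxylate | COC(=O)C1=C(OC)CC[C@H](Br)C1(C)C | intermediate
10 | [(5S)-5-bromo-2-methoxy-6,6-dimethylcyclohex-1-en-1-yl]methanol | OCC1=C(OC)CC[C@H](Br)C1(C)C | intermediate (not isolated)
11 | (4S)-4-bromo-3,3-dimethyl-2-methylidenecyclohexan-1-one | C=C1C(=O)CC[C@H](Br)C1(C)C | intermediate
12 | isoprene (2-methylbuta-1,3-diene) | C=CC(C)=C | starting material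
13 | (6R,10S)-10-bromo-3,11,11-trimethylspiro[5.5]undec-2-en-7-one | O=C1CC[C@H](Br)C(C)(C)[C@]12CCC(C)=CC2 | intermediate
14 | (2S,3R,6R,10S)-10-bromo-2,3-epoxy-3,11,11-trimethylspiro[5.5]undecan-7-one (epoxide oxygen anti to C7) | O=C1CC[C@H](Br)C(C)(C)[C@]12CC[C@@]3(C)O[C@H]3C2 | intermediate
15 | (2R,3R,6R,10S)-10-bromo-2-chloro-3-hydroxy-3,11,11-trimethylspiro[5.5]undecan-7-one | O=C1CC[C@H](Br)C(C)(C)[C@]12CC[C@@](C)(O)[C@H](Cl)C2 | intermediate
16 | (2R,3R,6R,10S)-3,10-dibromo-2-chloro-3,11,11-trimethylspiro[5.5]undecan-7-one | O=C1CC[C@H](Br)C(C)(C)[C@]12CC[C@@](C)(Br)[C@H](Cl)C2 | intermediate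
17 | (2R,3R,6S,10S)-3,10-dibromo-2-chloro-3,11,11-trimethyl-7-methylidenespiro[5.5]undecane | C=C1CC[C@H](Br)C(C)(C)[C@]12CC[C@@](C)(Br)[C@H](Cl)C2 | target

Total step count: 11.
Longest linear sequence: 11 steps (1 → 17); methyl acetoacetate 4 and isoprene 12 enter as commercial compounds.

Steps most likely to fail

Step 3. The risk is that E2 loss of triflate, or attack of the dianion on bromine with expulsion of chloride, outruns SN2 at the β-branched, β-bromo triflate. The fallback builds the carbon chain first and takes the bromonium ion from an epoxide, so no substitution next to a halogen is needed; it sets out from 4 and comes back at 9. The dianion of 4 would be alkylated with prenyl bromide to give methyl 7-methyl-3-oxooct-6-enoate F1. Trimethyl orthoformate and catalytic acid would convert it into methyl (2E)-3-methoxy-7-methylocta-2,6-dienoate F2. Shi epoxidation (fructose-derived ketone of the enantiomeric series that gives the 6R product, Oxone, buffered MeCN/water, 0 °C) should epoxidise the electron-rich prenyl alkene to methyl (2E,6R)-6,7-epoxy-3-methoxy-7-methyloct-2-enoate F3. LiBr in AcOH/THF would open the epoxide at the secondary carbon with inversion to give methyl (2E,6S)-6-bromo-7-hydroxy-3-methoxy-7-methyloct-2-enoate F4. In (CF3)2CHOH with catalytic TfOH the tertiary alcohol would ionise with bromine participation to the same ion 8 and cyclise to 9.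

Step 10. The risk is E1 elimination to allylic chlorides, or capture of the C3 cation by the C7 carbonyl oxygen, in place of bromide substitution. The fallback sets out from 13 and comes back at 16, replacing steps 8–10 by one anti bromochlorination of the alkene with tetrabutylammonium dichlorobromate (Bu4N+ BrCl2−) in CH2Cl2 at −40 °C. The bromonium ion should form on the face anti to C7 and be opened trans-diaxially by chloride at C2, as in diaxial additions to steroid 2-enes, against the usual Markovnikov preference. New compounds on its way: none F0.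

Step 11. The risk is loss of HBr from the tertiary bromide, or reductive removal of the vicinal halogens by low-valent titanium, during slow methylenation of the hindered ketone. The fallback is a two-stage Peterson olefination that sets out from 16 and comes back at 17. Me3SiCH2MgCl with CeCl3 in THF at −78 °C would add to the ketone to give (2R,3R,10S)-3,10-dibromo-2-chloro-3,11,11-trimethyl-7-[(trimethylsilyl)methyl]spiro[5.5]undecan-7-ol (C7 epimers, other centres as in 16) F5. HF·pyridine in MeCN at 0 °C would then effect acid-promoted anti elimination to 17.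

Further compounds
F1 | step 3 | methyl 7-methyl-3-oxooct-6-enoate | COC(=O)CC(=O)CCC=C(C)C
F2 | step 3 | methyl (2E)-3-methoxy-7-methylocta-2,6-dienoate | COC(=O)/C=C(/OC)CCC=C(C)C
F3 | step 3 | methyl (2E,6R)-6,7-epoxy-3-methoxy-7-methyloct-2-enoate | COC(=O)/C=C(/OC)CC[C@H]1OC1(C)C
F4 | step 3 | methyl (2E,6S)-6-bromo-7-hydroxy-3-methoxy-7-methyloct-2-enoate | COC(=O)/C=C(/OC)CC[C@H](Br)C(C)(C)O
F0 | step 10 | none | none
F5 | step 11 | (2R,3R,10S)-3,10-dibromo-2-chloro-3,11,11-trimethyl-7-[(trimethylsilyl)methyl]spiro[5.5]undecan-7-ol | C[Si](C)(C)CC1(O)CC[C@H](Br)C(C)(C)[C@]12CC[C@@](C)(Br)[C@H](Cl)C2
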